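**Strategy.** The benzene ring (C4a, C5, C6, C7, C8, C8a) is made last, from three alkynes. Two of them, C4a≡C5 and C8a≡C8, already hang on the quaternary carbon C2, one through C3–C4 and one through O1. A single ruthenium-catalysed [2+2+2] cycloaddition with ethynylboronate (C6–C7) should therefore close the arene and the fused dihydropyran ring at once and leave boron at C6 as a masked hydroxyl. The precursor is a 1,7-diyne: a tertiary methyl ynol ether with a but-3-ynyl arm and the finished side chain. All three stereocentres come from purchased chiral building blocks. The terminal alkyne stays C-silylated until the ynol ether is made, because the acetylide methylation would otherwise also cap C5.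

Key step: step 9

Assumption: compounds 1, 2, 8, 13 and 20 are purchased, with 1, 2 and 8 as single enantiomers.
Atom labels follow the chroman numbering of the target (O1, C2, C3, C4, C4a, C5–C8, C8a; side chain C1'–C13').

**Step 1**
Reactants: 1 (R)-citronellyl bromide [(6R)-8-bromo-2,6-dimethyloct-2-ene]; 2 (S)-1-bromo-3-chloro-2-methylpropane
Product: 4 (6S,10R)-11-chloro-2,6,10-trimethylundec-2-ene, via citronellylmagnesium bromide 3 (not isolated)
Conditions: Mg, THF, 40 °C; then 2, Li2CuCl4 (3 mol%), THF, −10 → 0 °C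
Reagents that add atoms: none
Why: Copper-catalysed Grignard cross-coupling (Kochi type) should join C6' to C5' at the C–Br bond of 2 and spare its C–Cl bond, and since no bond at a stereocentre is made or broken, C8' (from 1) and C4' (from 2) are carried over as bought.

**Step 2**
Reactants: 4 (6S,10R)-11-chloro-2,6,10-trimethylundec-2-ene
Product: 6 (3R,7S)-3,7,11-trimethyldodec-10-en-1-ol, via C14 alkylmagnesium chloride 5 (not isolated)
Conditions: Mg, I2 (cat.), THF, reflux; then (CH2O)n, THF, 0 °C → rt; aq. NH4Cl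
Reagents that add atoms: formaldehyde (from paraformaldehyde), C=O
Why: Grignard addition to formaldehyde should add the single carbon C2' as a primary alcohol, with the alkene and both stereocentres inert.

**Step 3**
Reactants: 6 (3R,7S)-3,7,11-trimethyldodec-10-en-1-ol
Product: 7 (6S,10R)-12-bromo-2,6,10-trimethyldodec-2-ene
Conditions: CBr4, PPh3, CH2Cl2, 0 °C → rt
Reagents that add atoms: tetrabromomethane, BrC(Br)(Br)Br
Why: Appel bromination converts the primary alcohol into the bromide under neutral conditions that spare the trisubstituted alkene.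

**Step 4**
Reactants: 8 (S)-2-methylglycidol [[(2S)-2-methyloxiran-2-yl]methanol]
Product: 9 [(2R)-2-methyloxiran-2-yl]methyl 4-methylbenzenesulfonate
Conditions: TsCl, Et3N, DMAP (cat.), CH2Cl2, −10 → 0 °C
Reagents that add atoms: 4-toluenesulfonyl chloride, Cc1ccc(cc1)S(Cl)(=O)=O
Why: Tosylate formation at the primary alcohol leaves the quaternary stereocentre untouched (the descriptor changes from S to R only because the substituent priorities change) and gives a crystalline electrophile.

**Step 5**
Reactants: 7 (6S,10R)-12-bromo-2,6,10-trimethyldodec-2-ene; 9 [(2R)-2-methyloxiran-2-yl]methyl 4-methylbenzenesulfonate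
Product: 12 (2R)-2-methyl-2-[(4R,8S)-4,8,12-trimethyltridec-11-en-1-yl]oxirane, via C15 alkylmagnesium bromide 10 (not isolated), via hydroxy tosylate 11 (not isolated)
Conditions: Mg, THF, 40 °C; then CuI (10 mol%), 9, THF, −40 → −20 °C; MeOH quench; K2CO3, MeOH, rt
Reagents that add atoms: none
Why: Copper-catalysed Grignard opening of the glycidyl sulfonate at its unsubstituted oxirane carbon (C1'), followed by Williamson-type 3-exo-tet closure of the tertiary alkoxide onto the neopentyl-type tosylate carbon (C3), should give the new epoxide, and because no bond to C2 is made or broken its configuration is that of 9.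

**Step 6**
Reactants: 12 (2R)-2-methyl-2-[(4R,8S)-4,8,12-trimethyltridec-11-en-1-yl]oxirane; 13 triisopropyl(prop-1-yn-1-yl)silane
Product: 15 (5R,9R,13S)-5,9,13,17-tetramethyl-1-(triisopropylsilyl)octadec-16-en-1-yn-5-ol, via lithiated silylpropyne 14 (not isolated)
Conditions: 13, n-BuLi, THF, −20 °C; then 12, DMPU, −20 °C → rt; H2O
Reagents that add atoms: none
Why: SN2 opening of the 2,2-disubstituted epoxide at its CH2 carbon by the propargylic lithium reagent, whose bulky silyl group favours reaction through the propargyl terminus, should form C3–C4 and free the tertiary alcohol with C2 unchanged.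

**Step 7**
Reactants: 15 (5R,9R,13S)-5,9,13,17-tetramethyl-1-(triisopropylsilyl)octadec-16-en-1-yn-5-ol
Product: 18 triisopropyl[(5R,9R,13S)-5,9,13,17-tetramethyl-5-(prop-1-yn-1-yloxy)octadec-16-en-1-yn-1-yl]silane, via dichlorovinyl ether 16 (not isolated), via lithium alkoxyacetylide 17 (not isolated)
Conditions: KH, THF, 0 °C; Cl2C=CHCl, −50 °C → rt; n-BuLi (2.5 equiv), −78 → −40 °C; MeI, DMPU, −78 °C → rt
Reagents that add atoms: trichloroethylene, ClC=C(Cl)Cl; iodomethane, CI
Why: Ynol ether synthesis through a 1,2-dichlorovinyl ether: the potassium tertiary alkoxide adds to dichloroacetylene generated from trichloroethylene, n-BuLi then causes dehydrochlorination and chlorine–lithium exchange, and the lithium alkoxyacetylide is C-methylated, while the silyl cap prevents deprotonation and methylation at C5.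

**Step 8**
Reactants: 18 triisopropyl[(5R,9R,13S)-5,9,13,17-tetramethyl-5-(prop-1-yn-1-yloxy)octadec-16-en-1-yn-1-yl]silane
Product: 19 (5R,9R,13S)-5,9,13,17-tetramethyl-5-(prop-1-yn-1-yloxy)octadec-16-en-1-yne
Conditions: TBAF, THF, 0 °C → rt; Et3N-treated silica, kept below 25 °C and used at once
Reagents that add atoms: none
Why: Fluoride-induced protodesilylation of the alkynylsilane proceeds under basic conditions, to which the acid- and heat-sensitive ynol ether should be inert.

**Step 9**
Reactants: 19 (5R,9R,13S)-5,9,13,17-tetramethyl-5-(prop-1-yn-1-yloxy)octadec-16-en-1-yne; 20 ethynylboronic acid pinacol ester (2-ethynyl-4,4,5,5-tetramethyl-1,3,2-dioxaborolane)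
Product: 21 2-[(2R)-2,8-dimethyl-2-[(4R,8S)-4,8,12-trimethyltridec-11-en-1-yl]-3,4-dihydro-2H-chromen-6-yl]-4,4,5,5-tetramethyl-1,3,2-dioxaborolane
Conditions: Cp*RuCl(cod) (10 mol%), 20 (3 equiv), ClCH2CH2Cl, rt, 19 added slowly
Reagents that add atoms: none
Why: Loss of cod gives the Cp*RuCl fragment (divalent ruthenium), which binds both alkynes of 19 and couples them oxidatively to a ruthenacyclopentadiene (tetravalent ruthenium), forming C4a–C8a; the boronate alkyne then inserts at the less hindered Ru–C5 bond (C5–C6) and reductive elimination forms C7–C8 and releases the arene. The closest known reaction type is the Cp*RuCl(cod)-catalysed [2+2+2] cycloaddition of 1,6- and 1,7-diynes with alkynylboronates, and heteroatom-substituted alkynes (ynamides, alkynyl ethers) are established partners in such cyclotrimerisations. The dihydropyran ring (O1, C2, C3, C4, C4a, C8a) closes in the oxidative cyclisation, an intramolecular alkyne–alkyne coupling helped by the gem-disubstituted C2, and the benzene ring closes in the final reductive elimination from the seven-membered ruthenacycle. No stereocentre is formed, and C2, C4', C8' and the remote trisubstituted alkene are spectators. The step needs cross- over homo-trimerisation, which the tether, the excess of 20 and the slow addition of 19 should secure, and it needs boron at C6, which sterics should secure because the boron-bearing alkyne carbon bonds to the unsubstituted terminus C5 and so ends meta to the methyl-bearing C8. Working at room temperature avoids retro-ene loss of the tertiary-alkyl ynol ether.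

**Step 10**
Reactants: 21 2-[(2R)-2,8-dimethyl-2-[(4R,8S)-4,8,12-trimethyltridec-11-en-1-yl]-3,4-dihydro-2H-chromen-6-yl]-4,4,5,5-tetramethyl-1,3,2-dioxaborolane
Product: 22 (2R)-2,8-dimethyl-2-[(4R,8S)-4,8,12-trimethyltridec-11-en-1-yl]-3,4-dihydro-2H-chromen-6-ol
Conditions: NaBO3·4H2O, THF/H2O, rt, under N2
Reagents that add atoms: sodium perborate, [Na+].[O-]OB=O
Why: Oxidation of the aryl boronate (peroxide attack on boron, 1,2-aryl shift from boron to oxygen, hydrolysis) should give the C6 phenol with oxygen exactly where boron was, perborate being too mild to epoxidise the alkene.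

**Compound list**

1 | (R)-citronellyl bromide, (6R)-8-bromo-2,6-dimethyloct-2-ene | CC(C)=CCC[C@@H](C)CCBr | starting material
2 | (S)-1-bromo-3-chloro-2-methylpropane | BrC[C@@H](C)CCl | starting material
3 | [(3R)-3,7-dimethyloct-6-en-1-yl]magnesium bromide | CC(C)=CCC[C@@H](C)CC[Mg]Br | intermediate
4 | (6S,10R)-11-chloro-2,6,10-trimethylundec-2-ene | CC(C)=CCC[C@@H](C)CCC[C@@H](C)CCl | intermediate
5 | [(2R,6S)-2,6,10-trimethylundec-9-en-1-yl]magnesium chloride | CC(C)=CCC[C@@H](C)CCC[C@@H](C)C[Mg]Cl | intermediate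
6 | (3R,7S)-3,7,11-trimethyldodec-10-en-1-ol | CC(C)=CCC[C@@H](C)CCC[C@@H](C)CCO | intermediate
7 | (6S,10R)-12-bromo-2,6,10-trimethyldodec-2-ene | CC(C)=CCC[C@@H](C)CCC[C@@H](C)CCBr | intermediate
8 | (S)-2-methylglycidol, [(2S)-2-methyloxiran-2-yl]methanol | OC[C@@]1(C)CO1 | starting material
9 | [(2R)-2-methyloxiran-2-yl]methyl 4-methylbenzenesulfonate | Cc1ccc(cc1)S(=O)(=O)OC[C@@]1(C)CO1 | intermediate
10 | [(3R,7S)-3,7,11-trimethyldodec-10-en-1-yl]magnesium bromide | CC(C)=CCC[C@@H](C)CCC[C@@H](C)CC[Mg]Br | intermediate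
11 | (2R,6R,10S)-2-hydroxy-2,6,10,14-tetramethylpentadec-13-en-1-yl 4-methylbenzenesulfonate | CC(C)=CCC[C@@H](C)CCC[C@@H](C)CCC[C@@](C)(O)COS(=O)(=O)c1ccc(C)cc1 | intermediate
12 | (2R)-2-methyl-2-[(4R,8S)-4,8,12-trimethyltridec-11-en-1-yl]oxirane | CC(C)=CCC[C@@H](C)CCC[C@@H](C)CCC[C@]1(C)CO1 | intermediate
13 | triisopropyl(prop-1-yn-1-yl)silane | CC#C[Si](C(C)C)(C(C)C)C(C)C | starting material
14 | [3-(triisopropylsilyl)prop-2-yn-1-yl]lithium | [Li]CC#C[Si](C(C)C)(C(C)C)C(C)C | intermediate
15 | (5R,9R,13S)-5,9,13,17-tetramethyl-1-(triisopropylsilyl)octadec-16-en-1-yn-5-ol | CC(C)=CCC[C@@H](C)CCC[C@@H](C)CCC[C@@](C)(O)CCC#C[Si](C(C)C)(C(C)C)C(C)C | intermediate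
16 | triisopropyl[(5R,9R,13S)-5-{[(E)-1,2-dichloroethenyl]oxy}-5,9,13,17-tetramethyloctadec-16-en-1-yn-1-yl]silane | CC(C)=CCC[C@@H](C)CCC[C@@H](C)CCC[C@@](C)(O/C(Cl)=C\Cl)CCC#C[Si](C(C)C)(C(C)C)C(C)C | intermediate
17 | [2-{[(5R,9R,13S)-5,9,13,17-tetramethyl-1-(triisopropylsilyl)octadec-16-en-1-yn-5-yl]oxy}ethynyl]lithium | CC(C)=CCC[C@@H](C)CCC[C@@H](C)CCC[C@@](C)(OC#C[Li])CCC#C[Si](C(C)C)(C(C)C)C(C)C | intermediate
18 | triisopropyl[(5R,9R,13S)-5,9,13,17-tetramethyl-5-(prop-1-yn-1-yloxy)octadec-16-en-1-yn-1-yl]silane | CC(C)=CCC[C@@H](C)CCC[C@@H](C)CCC[C@@](C)(OC#CC)CCC#C[Si](C(C)C)(C(C)C)C(C)C | intermediate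
19 | (5R,9R,13S)-5,9,13,17-tetramethyl-5-(prop-1-yn-1-yloxy)octadec-16-en-1-yne | CC(C)=CCC[C@@H](C)CCC[C@@H](C)CCC[C@](C)(CCC#C)OC#CC | intermediate
20 | ethynylboronic acid pinacol ester, 2-ethynyl-4,4,5,5-tetramethyl-1,3,2-dioxaborolane | C#CB1OC(C)(C)C(C)(C)O1 | starting material
21 | 2-[(2R)-2,8-dimethyl-2-[(4R,8S)-4,8,12-trimethyltridec-11-en-1-yl]-3,4-dihydro-2H-chromen-6-yl]-4,4,5,5-tetramethyl-1,3,2-dioxaborolane | CC(C)=CCC[C@@H](C)CCC[C@@H](C)CCC[C@]1(C)CCc2cc(B3OC(C)(C)C(C)(C)O3)cc(C)c2O1 | intermediate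
22 | (2R)-2,8-dimethyl-2-[(4R,8S)-4,8,12-trimethyltridec-11-en-1-yl]-3,4-dihydro-2H-chromen-6-ol | CC(C)=CCC[C@@H](C)CCC[C@@H](C)CCC[C@]1(C)CCc2cc(O)cc(C)c2O1 | target

**Totals**

Total step count: 10.
Longest linear sequence: 9 steps (steps 1–3 and 5–10; step 4 is a one-step side branch).

**Steps most likely to fail, with fallbacks**

Step 9 (cycloaddition). What may go wrong: insertion of the boronate alkyne in the reverse orientation, self-trimerisation of the diyne through its terminal alkyne, or decomposition of the ynol ether on ruthenium. The fallback is a classical aryl ether closure that forms O1–C8a last and needs no ynol ether; it sets out from epoxide 12. Purchased 2-bromo-5-methoxy-1,3-dimethylbenzene is brominated at one benzylic methyl (NBS, AIBN, PhCF3, reflux) to 2-bromo-1-(bromomethyl)-5-methoxy-3-methylbenzene F1. Its Grignard reagent (2-bromo-5-methoxy-3-methylbenzyl)magnesium bromide F2 (Mg, Et2O, 0 °C) should open 12 at the CH2 carbon under CuI catalysis (THF, −30 → 0 °C) to give (3R,7R,11S)-1-(2-bromo-5-methoxy-3-methylphenyl)-3,7,11,15-tetramethylhexadec-14-en-3-ol F3. Palladium-catalysed intramolecular C–O coupling (Pd(OAc)2, 2-(di-tert-butylphosphino)-1,1'-binaphthyl, Cs2CO3, toluene, 80 °C) should then close the dihydropyran ring without touching C2 and give (2R)-6-methoxy-2,8-dimethyl-2-[(4R,8S)-4,8,12-trimethyltridec-11-en-1-yl]-3,4-dihydro-2H-chromene F4. Thiolate demethylation (NaSEt, DMF, 120 °C) comes back to the route at the target 22.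

Step 7 (ynol ether formation). What may go wrong: sluggish or incomplete addition of the hindered tertiary alkoxide to dichloroacetylene, and base-induced side reactions of trichloroethylene. The fallback builds the ynol ether from the formate ester and sets out from 15. Formylation (acetic formic anhydride, pyridine, 0 °C) should give (5R,9R,13S)-5,9,13,17-tetramethyl-1-(triisopropylsilyl)octadec-16-en-1-yn-5-yl formate F5. Dichloromethylenation of the formate carbonyl (PPh3, CCl4, THF, 60 °C) should give triisopropyl[(5R,9R,13S)-5-[(2,2-dichloroethenyl)oxy]-5,9,13,17-tetramethyloctadec-16-en-1-yn-1-yl]silane F6. Treatment with n-BuLi (2.2 equiv, THF, −78 °C) should convert F6 into the lithium alkoxyacetylide 17, where the route is rejoined and methylation gives 18.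

Step 6 (propargylation). What may go wrong: slow SN2 attack at the neopentyl-type epoxide carbon and competing reaction through the allenyl terminus of the ambident anion. The fallback is ring expansion followed by alkynylation with an unambiguous acetylide; it sets out from 12. Dimethylsulfoxonium methylide (Me3S(O)I, KOtBu, t-BuOH, 60 °C) should expand the epoxide, with C2 untouched, to (2R)-2-methyl-2-[(4R,8S)-4,8,12-trimethyltridec-11-en-1-yl]oxetane F7. Lithium (triisopropylsilyl)acetylide F8 (from purchased ethynyltriisopropylsilane and n-BuLi, THF, −78 °C) with BF3·OEt2 should open F7 at its unsubstituted carbon C4 and come back to the route at 15.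

**Further compounds**

F1 | step 9 | 2-bromo-1-(bromomethyl)-5-methoxy-3-methylbenzene | COc1cc(C)c(Br)c(CBr)c1
F2 | step 9 | (2-bromo-5-methoxy-3-methylbenzyl)magnesium bromide | COc1cc(C)c(Br)c(C[Mg]Br)c1
F3 | step 9 | (3R,7R,11S)-1-(2-bromo-5-methoxy-3-methylphenyl)-3,7,11,15-tetramethylhexadec-14-en-3-ol | CC(C)=CCC[C@@H](C)CCC[C@@H](C)CCC[C@@](C)(O)CCc1cc(OC)cc(C)c1Br
F4 | step 9 | (2R)-6-methoxy-2,8-dimethyl-2-[(4R,8S)-4,8,12-trimethyltridec-11-en-1-yl]-3,4-dihydro-2H-chromene | CC(C)=CCC[C@@H](C)CCC[C@@H](C)CCC[C@]1(C)CCc2cc(OC)cc(C)c2O1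
F5 | step 7 | (5R,9R,13S)-5,9,13,17-tetramethyl-1-(triisopropylsilyl)octadec-16-en-1-yn-5-yl formate | CC(C)=CCC[C@@H](C)CCC[C@@H](C)CCC[C@@](C)(OC=O)CCC#C[Si](C(C)C)(C(C)C)C(C)C
F6 | step 7 | triisopropyl[(5R,9R,13S)-5-[(2,2-dichloroethenyl)oxy]-5,9,13,17-tetramethyloctadec-16-en-1-yn-1-yl]silane | CC(C)=CCC[C@@H](C)CCC[C@@H](C)CCC[C@@](C)(OC=C(Cl)Cl)CCC#C[Si](C(C)C)(C(C)C)C(C)C
F7 | step 6 | (2R)-2-methyl-2-[(4R,8S)-4,8,12-trimethyltridec-11-en-1-yl]oxetane | CC(C)=CCC[C@@H](C)CCC[C@@H](C)CCC[C@]1(C)CCO1
F8 | step 6 | lithium (triisopropylsilyl)acetylide | [Li]C#C[Si](C(C)C)(C(C)C)C(C)C
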